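**Retrosynthetic overview**
- The last operation breaks three bonds at once: the benzylic C7–OAr ether, the oxolane C3–O bond and the lactone C1–O bond. This leads back to natural (2S)-pinocembrin and an acyclic cis-epoxy γ-hydroxy enoate.
- Forward, the phenoxide opens the epoxide at the benzylic carbon (inversion), the freed alkoxide closes the oxolane by oxa-Michael addition, and the γ-lactone then closes. Both new rings form in that one step; the flavanone rings are bought intact.
- The epoxy enoate comes from cross-metathesis of an epoxy vinyl carbinol with methyl acrylate; the cis-epoxide comes from catalyst-controlled epoxidation of a (Z)-dienol.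
- The (Z)-dienol comes from phenylacetylene and (R)-epichlorohydrin by alkynylation, semi-hydrogenation and one-carbon ylide homologation.

Chain numbering used below: C1 lactone carbonyl, C2 CH2, C3 ring-fusion carbon on the oxolane O, C4 ring-fusion carbon on the lactone O, C5 ring CH2, C6 oxolane carbon bearing the side chain, C7 benzylic carbon. The target is (3R,4R,6S,7S) with a (2S)-flavanone.

Assumption: natural (2S)-pinocembrin is bought enantiopure, and the Shi ketone for cis-alkenes is a known catalyst made separately from D-glucose (not counted as a step).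

**Route**

Step 1
Reactants: 1 phenylacetylene; 2 (R)-epichlorohydrin
Product: 4 (2R)-1-chloro-5-phenylpent-4-yn-2-ol, via lithium phenylacetylide 3 (not isolated)
Conditions: n-BuLi, THF, −78 °C; BF3·OEt2, then 2, −78 °C; aq. NH4Cl
Reagents that add atoms: none
Why: Yamaguchi-type alkynylation, in which BF3-activated 2 is opened by acetylide 3 by SN2 at the unsubstituted ring carbon only, so the chloride and the stereocentre are untouched and the (R) centre of 2 becomes C4 with unchanged descriptor.

Step 2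
Reactants: 4 (2R)-1-chloro-5-phenylpent-4-yn-2-ol
Product: 5 (2R,4Z)-1-chloro-5-phenylpent-4-en-2-ol
Conditions: H2 (1 atm), Pd/CaCO3 poisoned with Pb(OAc)2, quinoline, EtOAc, rt
Reagents that add atoms: none
Why: Lindlar semi-hydrogenation adds H2 syn on the poisoned palladium surface and stops at the (Z)-styrene, the geometry a cis-epoxide needs, while the alkyl chloride and the carbinol centre are inert.

Step 3
Reactants: 5 (2R,4Z)-1-chloro-5-phenylpent-4-en-2-ol
Product: 7 (3R,5Z)-6-phenylhexa-1,5-dien-3-ol, via allyl epoxide 6 (not isolated)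
Conditions: Me3S+ I− (4 equiv), n-BuLi (4 equiv), THF, −10 °C to rt
Reagents that add atoms: trimethylsulfonium iodide, C[S+](C)C.[I-]
Why: One-carbon epoxide-to-allylic-alcohol homologation with excess dimethylsulfonium methylide (Corey–Chaykovsky ylide), which first closes the chlorohydrin to terminal epoxide 6, then opens it at CH2, after which the sulfonium betaine loses Me2S by ylide-mediated β-elimination; no bond to the (R) centre is broken.

Step 4
Reactants: 7 (3R,5Z)-6-phenylhexa-1,5-dien-3-ol
Product: 8 (2R)-1-[(2S,3R)-3-phenyloxiran-2-yl]but-3-en-2-ol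
Conditions: Shi D-glucose-derived N-Boc spiro-oxazolidinone ketone (25 mol%), Oxone (2KHSO5·KHSO4·K2SO4), K2CO3, Bu4NHSO4, DME–dimethoxymethane, aq. K2CO3–AcOH buffer (pH 8), −10 °C
Reagents that add atoms: potassium peroxymonosulfate KHSO5 (from Oxone), [K+].[O-]S(=O)(=O)OO
Why: Shi asymmetric epoxidation with the ketone developed for cis-alkenes, whose electrophilic dioxirane should attack the electron-rich cis-styrene and leave the deactivated vinyl carbinol; oxygen transfer is stereospecific (cis-epoxide) and the face is chosen by the catalyst (spiro transition state with phenyl next to the oxazolidinone; the catalyst enantiomer that turns cis-β-methylstyrene into its (1R,2S)-oxide), which sets C6 (S) and C7 (R), the minor face diastereomer being removed on Et3N-deactivated silica.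

Step 5
Reactants: 8 (2R)-1-[(2S,3R)-3-phenyloxiran-2-yl]but-3-en-2-ol; 9 methyl acrylate
Product: 10 methyl (2E,4R)-4-hydroxy-5-[(2S,3R)-3-phenyloxiran-2-yl]pent-2-enoate
Conditions: second-generation Hoveyda–Grubbs catalyst RuCl2(H2IMes)(=CH-C6H4-2-OiPr) (5 mol%), 9 (5 equiv), CH2Cl2, 40 °C
Reagents that add atoms: none
Why: Olefin cross-metathesis of a terminal allylic alcohol with an electron-poor acrylate is a selective, E-selective pairing; the epoxide is the only other functional group and no stereocentre is touched.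

Step 6
Reactants: 10 methyl (2E,4R)-4-hydroxy-5-[(2S,3R)-3-phenyloxiran-2-yl]pent-2-enoate (1.3 equiv); 11 (2S)-pinocembrin
Product: 14 (3aR,5S,6aR)-5-[(S)-{[(2S)-5-hydroxy-4-oxo-2-phenyl-3,4-dihydro-2H-chromen-7-yl]oxy}(phenyl)methyl]tetrahydrofuro[3,2-b]furan-2(3H)-one (CNP0152032.1), via aryl ether diol enoate 12 (not isolated), via oxolane hydroxy ester 13 (not isolated)
Conditions: CsF (1.5 equiv), DMF, 50 °C; then DBU (0.2 equiv), rt; AcOH quench
Reagents that add atoms: none
Why: Proposed new method: the caesium phenoxide of the 7-OH of 11 (the only acidic phenol, the 5-OH being hydrogen-bonded to the ketone) opens the cis-epoxide at the benzylic carbon by SN2 with inversion and sets C7 (S) (closest known reaction: CsF- or hydroxide-mediated phenol opening of 3-phenyloxiranes at the benzylic carbon), the freed C6 alkoxide adds reversibly to the enoate by 5-exo oxa-Michael addition to close the oxolane (12 to 13), and only the C3 epimer with the acetate arm cis to the C4 hydroxyl can lactonise, which drains the equilibrium into the cis-fused γ-lactone and sets C3 (R) (closest known reaction: base-mediated oxa-Michael/lactonisation of γ,ε-dihydroxy enoates to furo[3,2-b]furanones in styryl-lactone synthesis).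

**Compound list**

1 | phenylacetylene | C#Cc1ccccc1 | starting material
2 | (R)-epichlorohydrin | ClC[C@H]1CO1 | starting material
3 | lithium phenylacetylide | [Li]C#Cc1ccccc1 | intermediate (not isolated)
4 | (2R)-1-chloro-5-phenylpent-4-yn-2-ol | ClC[C@H](O)CC#Cc1ccccc1 | intermediate
5 | (2R,4Z)-1-chloro-5-phenylpent-4-en-2-ol | ClC[C@H](O)C/C=C\c1ccccc1 | intermediate
6 | (2R)-2-[(2Z)-3-phenylprop-2-en-1-yl]oxirane | C1[C@H](O1)C/C=C\c1ccccc1 | intermediate (not isolated)
7 | (3R,5Z)-6-phenylhexa-1,5-dien-3-ol | C=C[C@H](O)C/C=C\c1ccccc1 | intermediate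
8 | (2R)-1-[(2S,3R)-3-phenyloxiran-2-yl]but-3-en-2-ol | C=C[C@H](O)C[C@@H]1O[C@@H]1c1ccccc1 | intermediate
9 | methyl acrylate | C=CC(=O)OC | starting material
10 | methyl (2E,4R)-4-hydroxy-5-[(2S,3R)-3-phenyloxiran-2-yl]pent-2-enoate | COC(=O)/C=C/[C@H](O)C[C@@H]1O[C@@H]1c1ccccc1 | intermediate
11 | (2S)-pinocembrin, (2S)-5,7-dihydroxy-2-phenyl-2,3-dihydro-4H-chromen-4-one | O=C1C[C@@H](c2ccccc2)Oc2cc(O)cc(O)c12 | starting material
12 | methyl (2E,4R,6S,7S)-4,6-dihydroxy-7-{[(2S)-5-hydroxy-4-oxo-2-phenyl-3,4-dihydro-2H-chromen-7-yl]oxy}-7-phenylhept-2-enoate | COC(=O)/C=C/[C@H](O)C[C@H](O)[C@@H](Oc1cc(O)c2c(c1)O[C@H](c1ccccc1)CC2=O)c1ccccc1 | intermediate (not isolated)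
13 | methyl 2-[(2R,3R,5S)-3-hydroxy-5-[(S)-{[(2S)-5-hydroxy-4-oxo-2-phenyl-3,4-dihydro-2H-chromen-7-yl]oxy}(phenyl)methyl]oxolan-2-yl]acetate | COC(=O)C[C@H]1O[C@H]([C@@H](Oc2cc(O)c3c(c2)O[C@H](c2ccccc2)CC3=O)c2ccccc2)C[C@H]1O | intermediate (not isolated)
14 | (3aR,5S,6aR)-5-[(S)-{[(2S)-5-hydroxy-4-oxo-2-phenyl-3,4-dihydro-2H-chromen-7-yl]oxy}(phenyl)methyl]tetrahydrofuro[3,2-b]furan-2(3H)-one | O=C1C[C@H]2O[C@H]([C@@H](Oc3cc(O)c4c(c3)O[C@H](c3ccccc3)CC4=O)c3ccccc3)C[C@H]2O1 | target

**Totals**
Total step count: 6. Longest linear sequence: 6 steps (1 and 2 to 14 through 4, 5, 7, 8 and 10).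

**Three steps most likely to fail**

Step 6 (cascade). The main dangers are base-induced epimerisation of the flavanone C2 through its chalcone, phenoxide attack at C6 instead of C7, and a stall at the trans oxolane ester. The fallback sets out from 10 and comes back to the route at 14, and it keeps pinocembrin away from base by ending in a neutral Mitsunobu etherification. Compound 10 is taken through the same opening, oxa-Michael and lactonisation sequence with 4-methoxyphenol (CsF, DMF, 50 °C). This passes methyl (2E,4R,6S,7S)-4,6-dihydroxy-7-(4-methoxyphenoxy)-7-phenylhept-2-enoate F1 and methyl 2-[(2R,3R,5S)-3-hydroxy-5-[(S)-(4-methoxyphenoxy)(phenyl)methyl]oxolan-2-yl]acetate F2, neither isolated, and gives (3aR,5S,6aR)-5-[(S)-(4-methoxyphenoxy)(phenyl)methyl]tetrahydrofuro[3,2-b]furan-2(3H)-one F3. Oxidative removal of the aryl group with (NH4)2Ce(NO3)6 in MeCN–H2O at 0 °C frees (3aR,5S,6aR)-5-[(S)-hydroxy(phenyl)methyl]tetrahydrofuro[3,2-b]furan-2(3H)-one F4. Mitsunobu inversion with 4-nitrobenzoic acid (PPh3, DIAD, THF) gives (R)-[(3aR,5S,6aR)-2-oxohexahydrofuro[3,2-b]furan-5-yl](phenyl)methyl 4-nitrobenzoate F5. Mild methanolysis (K2CO3, MeOH, 0 °C, then AcOH) gives (3aR,5S,6aR)-5-[(R)-hydroxy(phenyl)methyl]tetrahydrofuro[3,2-b]furan-2(3H)-one F6. A final Mitsunobu reaction of F6 with 11 (PPh3, DIAD, THF, 0 °C), selective for the 7-OH, inverts C7 once more and gives 14.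

Step 4 (Shi epoxidation). The facial selectivity on a substrate with a free allylic alcohol and a second alkene is untested, and epoxy alcohol 8 can cyclise by attack of its hydroxyl at the benzylic carbon under acid. The fallback sets out from 5 and comes back to the route at 8, and it replaces catalyst control by substrate direction. Chlorohydrin 5 has only one alkene and a homoallylic hydroxyl, so VO(acac)2 with t-BuOOH in CH2Cl2 (0 °C to rt) epoxidises it through a chair vanadate transition state with CH2Cl equatorial. The A(1,3) strain of the (Z)-alkene is expected to favour the 1,3-syn cis-epoxide, (2R)-1-chloro-3-[(2S,3R)-3-phenyloxiran-2-yl]propan-2-ol F7. The ylide homologation of step 3 (Me3S+ I−, n-BuLi, THF, −10 °C, quenched cold) then passes (2S,3R)-2-{[(2R)-oxiran-2-yl]methyl}-3-phenyloxirane F8, not isolated, and gives 8.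

Step 5 (cross-metathesis). Ruthenium hydrides can isomerise the allylic alcohol to a ketone, and the acid-sensitive aryl epoxide may not survive 40 °C with the catalyst. The fallback sets out from 8 and comes back to the route at 14, and it replaces methyl acrylate by carbon monoxide. Compound 8 is opened with 11 (CsF, DMF, 50 °C) at the benzylic carbon to give (2S)-7-{[(1S,2S,4R)-2,4-dihydroxy-1-phenylhex-5-en-1-yl]oxy}-5-hydroxy-2-phenyl-2,3-dihydro-4H-chromen-4-one F9. A divalent-palladium-catalysed oxycarbonylative bicyclisation (PdCl2 10 mol%, CuCl2, NaOAc, AcOH, CO 1 atm, rt) then closes both rings. The C6 hydroxyl adds 5-exo to the palladium-bound alkene, CO inserts, and the C4 hydroxyl captures the acyl palladium, which gives the cis-fused lactone 14 under buffered acidic conditions.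

**Further compounds**
F1 | step 6 | methyl (2E,4R,6S,7S)-4,6-dihydroxy-7-(4-methoxyphenoxy)-7-phenylhept-2-enoate | COC(=O)/C=C/[C@H](O)C[C@H](O)[C@@H](Oc1ccc(OC)cc1)c1ccccc1
F2 | step 6 | methyl 2-[(2R,3R,5S)-3-hydroxy-5-[(S)-(4-methoxyphenoxy)(phenyl)methyl]oxolan-2-yl]acetate | COC(=O)C[C@H]1O[C@H]([C@@H](Oc2ccc(OC)cc2)c2ccccc2)C[C@H]1O
F3 | step 6 | (3aR,5S,6aR)-5-[(S)-(4-methoxyphenoxy)(phenyl)methyl]tetrahydrofuro[3,2-b]furan-2(3H)-one | O=C1C[C@H]2O[C@H]([C@@H](Oc3ccc(OC)cc3)c3ccccc3)C[C@H]2O1
F4 | step 6 | (3aR,5S,6aR)-5-[(S)-hydroxy(phenyl)methyl]tetrahydrofuro[3,2-b]furan-2(3H)-one | O=C1C[C@H]2O[C@H]([C@@H](O)c3ccccc3)C[C@H]2O1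
F5 | step 6 | (R)-[(3aR,5S,6aR)-2-oxohexahydrofuro[3,2-b]furan-5-yl](phenyl)methyl 4-nitrobenzoate | O=C1C[C@H]2O[C@H]([C@H](OC(=O)c3ccc(cc3)[N+](=O)[O-])c3ccccc3)C[C@H]2O1
F6 | step 6 | (3aR,5S,6aR)-5-[(R)-hydroxy(phenyl)methyl]tetrahydrofuro[3,2-b]furan-2(3H)-one | O=C1C[C@H]2O[C@H]([C@H](O)c3ccccc3)C[C@H]2O1
F7 | step 4 | (2R)-1-chloro-3-[(2S,3R)-3-phenyloxiran-2-yl]propan-2-ol | ClC[C@H](O)C[C@@H]1O[C@@H]1c1ccccc1
F8 | step 4 | (2S,3R)-2-{[(2R)-oxiran-2-yl]methyl}-3-phenyloxirane | C1[C@H](O1)C[C@@H]2O[C@@H]2c3ccccc3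
F9 | step 5 | (2S)-7-{[(1S,2S,4R)-2,4-dihydroxy-1-phenylhex-5-en-1-yl]oxy}-5-hydroxy-2-phenyl-2,3-dihydro-4H-chromen-4-one | C=C[C@H](O)C[C@H](O)[C@@H](Oc1cc(O)c2c(c1)O[C@H](c1ccccc1)CC2=O)c1ccccc1
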